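## Retrosynthetic overview

1. Target 20 ⇒ tert-butyl ester 19 (acidolysis last) ⇒ C12–C13 cut: Negishi coupling of the C12 alkylzinc from iodide 16 with 3-bromo-2(5H)-furanone 17; the butenolide ring is bought intact and attached last.
2. C6–O cut: the tiglate is delivered to C6 (6α) of silyl dienolate 10 by [bis(tigloyloxy)iodo]benzene 13. This is the proposed new γ-acyloxylation and sets the only new stereocenter.
3. C8–C17 cut: Shapiro carboxylation (Boc2O) of the 8-ketone 5, made by ozonolysis of the exocyclic alkene 4 from dehydration of the 8α-alcohol.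
4. Rings A and B with C5, C9 and C10 are not built. They come intact from (+)-sclareolide 1, whose lactone ring is opened by LiAlH4. Ring order: decalin A/B (chiral pool), then butenolide appended in step 12.

Assumption: 3-bromo-2(5H)-furanone and 2,4,6-triisopropylbenzenesulfonyl hydrazide are bought as catalogue compounds; labdane numbering is used (C17 on C8; C11 and C12 the side-chain methylenes; C13–C16 the butenolide; TBSO = tert-butyldimethylsilyloxy), and the target is 5S,6S,9R,10R (5α-H, 6α-O, 9α-H, 10β-Me).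

## Route

Step 1
Reactants: 1 (+)-sclareolide
Product: 2 13,14,15,16-tetranorlabdane-8α,12-diol
Conditions: LiAlH4, THF, 0 °C → reflux
Reagents that add atoms: none
Why: Hydride reduction of the γ-lactone gives the primary C12 alcohol and frees the tertiary 8α-hydroxyl; C5, C8, C9 and C10 are untouched.

Step 2
Reactants: 2 13,14,15,16-tetranorlabdane-8α,12-diol
Product: 3 12-(TBSO)-13,14,15,16-tetranorlabdan-8α-ol
Conditions: TBSCl, imidazole, DMF, 0 °C → rt
Reagents that add atoms: tert-butyldimethylsilyl chloride, CC(C)(C)[Si](C)(C)Cl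
Why: Silyl ether protection occurs only at the primary hydroxyl because the tertiary C8 hydroxyl is too hindered for TBSCl/imidazole.

Step 3
Reactants: 3 12-(TBSO)-13,14,15,16-tetranorlabdan-8α-ol
Product: 4 12-(TBSO)-13,14,15,16-tetranorlabd-8(17)-ene
Conditions: SOCl2, pyridine, CH2Cl2, −78 °C
Reagents that add atoms: none
Why: E2 (Hofmann-type) dehydration of the chlorosulfite: with the C8–O bond equatorial only a C17 methyl hydrogen can be antiperiplanar, so the exocyclic alkene forms and the C8 stereocenter is removed.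

Step 4
Reactants: 4 12-(TBSO)-13,14,15,16-tetranorlabd-8(17)-ene
Product: 5 12-(TBSO)-13,14,15,16,17-pentanorlabdan-8-one
Conditions: O3, CH2Cl2/MeOH, −78 °C; then Me2S, −78 °C → rt
Reagents that add atoms: ozone, [O-][O+]=O
Why: Ozonolysis of the 1,1-disubstituted alkene with reductive work-up excises C17 and gives the C8 ketone; the C9 side chain stays in its equatorial, thermodynamically preferred β orientation.

Step 5
Reactants: 5 12-(TBSO)-13,14,15,16,17-pentanorlabdan-8-one
Product: 6 (E)-2,4,6-triisopropylbenzenesulfonylhydrazone of 5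
Conditions: 2,4,6-(i-Pr)3C6H2SO2NHNH2, cat. AcOH, THF, rt
Reagents that add atoms: 2,4,6-triisopropylbenzenesulfonyl hydrazide, NNS(=O)(=O)c1c(C(C)C)cc(C(C)C)cc1C(C)C
Why: Acid-catalysed hydrazone condensation places the sulfonamide nitrogen anti to the substituted C9 (E isomer), which pre-sets the regiochemistry of the Shapiro step.

Step 6
Reactants: 6 (E)-2,4,6-triisopropylbenzenesulfonylhydrazone of 5; 7 di-tert-butyl dicarbonate (Boc2O)
Product: 9 tert-butyl 12-(TBSO)-13,14,15,16-tetranorlabd-7-en-17-oate, via C8-vinyllithium 8 (not isolated)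
Conditions: n-BuLi (2.2 equiv), THF, −78 → 0 °C; then Boc2O, −78 °C → rt
Reagents that add atoms: none
Why: Shapiro reaction: syn-directed deprotonation at the unhindered C7 methylene, then loss of sulfinate and N2, gives the C8 vinyllithium with a regiodefined Δ7 alkene, and acylation by Boc2O installs C17 as the tert-butyl ester without touching C9.

Step 7
Reactants: 9 tert-butyl 12-(TBSO)-13,14,15,16-tetranorlabd-7-en-17-oate
Product: 10 17-tert-butoxy-12,17-bis(TBSO)-13,14,15,16-tetranorlabda-6,8(17)-diene (silyl ketene acetal of 9)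
Conditions: LiN(i-Pr)2, THF/DMPU, −78 °C; then TBSCl, −78 → 0 °C; non-aqueous work-up, used crude
Reagents that add atoms: tert-butyldimethylsilyl chloride, CC(C)(C)[Si](C)(C)Cl
Why: Kinetic γ-deprotonation at C6 (the C9–H is cross-conjugated and not acidic) gives the extended lithium dienolate, which is O-silylated to the silyl ketene acetal (dienolate silylation).

Step 8
Reactants: 11 (diacetoxyiodo)benzene, PhI(OAc)2; 12 tiglic acid
Product: 13 [bis(tigloyloxy)iodo]benzene
Conditions: 12 (2.1 equiv), PhCl, 50 °C, reduced pressure (AcOH distilled off)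
Reagents that add atoms: none
Why: Carboxylate ligand exchange at trivalent iodine is driven to the bis-tiglate by removing the more volatile acetic acid; the E geometry of the tiglate is unaffected.

Step 9
Reactants: 10 silyl ketene acetal of 9; 13 [bis(tigloyloxy)iodo]benzene
Product: 14 tert-butyl 12-(TBSO)-6α-tigloyloxy-13,14,15,16-tetranorlabd-7-en-17-oate
Conditions: TMSOTf (10 mol %), CH2Cl2, 4 Å MS, −78 → −40 °C
Reagents that add atoms: none
Why: Proposed new method: TMSOTf ionises 13 to [PhI(OTig)]+, which exchanges silicon for trivalent iodine at the dienolate oxygen to give an enolonium-type O-iodanyl dienolate that is electrophilic at C6 and C8; the tiglate ligand is then transferred to C6 (vinylogous, SN2''-type ligand coupling) with loss of PhI and return of the conjugated ester. C6 is preferred over C8 because C8 is fully substituted and flanked by C9 and the ketene-acetal oxygens, and the carboxylate arrives on the open α-face because the β-face of C6 is blocked by the syn-axial C4β and C10 methyls, which sets 6S (6α-O). The closest known reaction types are α-acyloxylation of silyl enol ethers and ketones with PhI(O2CR)2 and the vinylogous Rubottom γ-hydroxylation of silyl dienol ethers; a γ-selective, diastereoselective carboxylate transfer from a diacyloxy(aryl)iodane to an ester silyl dienolate has not been shown.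

Step 10
Reactants: 14 tert-butyl 12-(TBSO)-6α-tigloyloxy-13,14,15,16-tetranorlabd-7-en-17-oate
Product: 15 tert-butyl 12-hydroxy-6α-tigloyloxy-13,14,15,16-tetranorlabd-7-en-17-oate
Conditions: HF·pyridine, THF/pyridine, 0 °C → rt
Reagents that add atoms: none
Why: Buffered fluoride desilylation cleaves only the primary silyl ether; the tert-butyl and tiglate esters are inert and the tert-butyl ester cannot lactonise onto the new alcohol.

Step 11
Reactants: 15 tert-butyl 12-hydroxy-6α-tigloyloxy-13,14,15,16-tetranorlabd-7-en-17-oate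
Product: 16 tert-butyl 12-iodo-6α-tigloyloxy-13,14,15,16-tetranorlabd-7-en-17-oate
Conditions: I2, PPh3, imidazole, CH2Cl2, 0 °C → rt
Reagents that add atoms: iodine, [I][I]
Why: Garegg–Samuelsson (Appel-type) iodination: the alkoxyphosphonium ion of the primary alcohol is displaced by iodide (SN2) and the esters are untouched.

Step 12
Reactants: 16 tert-butyl 12-iodo-6α-tigloyloxy-13,14,15,16-tetranorlabd-7-en-17-oate; 17 3-bromo-2(5H)-furanone
Product: 19 tert-butyl 6α-tigloyloxylabda-7,13-dien-16,15-olid-17-oate, via alkylzinc iodide 18 (not isolated)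
Conditions: Zn dust, LiCl, THF, 40 °C; then 17, Pd(OAc)2 (3 mol %), SPhos (6 mol %), THF, rt
Reagents that add atoms: none
Why: Zinc inserts into the primary C–I bond to give an ester-tolerant alkylzinc iodide, and Negishi coupling catalysed by zerovalent palladium with the α-bromobutenolide forms the C12–C13 bond; the pseudo-equatorial, β-face-shielded allylic C6 ester is not ionised.

Step 13
Reactants: 19 tert-butyl 6α-tigloyloxylabda-7,13-dien-16,15-olid-17-oate
Product: 20 (5S,6S,9R,10R)-6α-tigloyloxylabda-7,13-dien-16,15-olid-17-oic acid (CNP0245290.2)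
Conditions: CF3CO2H/CH2Cl2 (1:4), 0 °C → rt
Reagents that add atoms: none
Why: Acidolysis of the tert-butyl ester by E1 loss of isobutene frees the C17 acid, while the tiglate, the butenolide and the allylic C6–O bond (ionisation disfavoured next to the electron-poor alkene) are stable to CF3CO2H.

## Compound list

1 | (+)-sclareolide, (3aR,5aS,9aS,9bR)-3a,6,6,9a-tetramethyldecahydronaphtho[2,1-b]furan-2(1H)-one (8α-O, 9α-H, 5α-H, 10β-Me) | C1C[C@@]3(C)OC(=O)C[C@@H]3[C@@]2(C)CCCC(C)(C)[C@H]12 | starting material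
2 | 13,14,15,16-tetranorlabdane-8α,12-diol | C1C[C@@](C)(O)[C@H](CCO)[C@@]2(C)CCCC(C)(C)[C@H]12 | intermediate
3 | 12-(TBSO)-13,14,15,16-tetranorlabdan-8α-ol | C1C[C@@](C)(O)[C@H](CCO[Si](C)(C)C(C)(C)C)[C@@]2(C)CCCC(C)(C)[C@H]12 | intermediate
4 | 12-(TBSO)-13,14,15,16-tetranorlabd-8(17)-ene | C1CC(=C)[C@H](CCO[Si](C)(C)C(C)(C)C)[C@@]2(C)CCCC(C)(C)[C@H]12 | intermediate
5 | 12-(TBSO)-13,14,15,16,17-pentanorlabdan-8-one (9β side chain, 9α-H) | C1CC(=O)[C@H](CCO[Si](C)(C)C(C)(C)C)[C@@]2(C)CCCC(C)(C)[C@H]12 | intermediate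
6 | (E)-2,4,6-triisopropylbenzenesulfonylhydrazone of 5 (N–N bond syn to C7) | C1C/C(=N\NS(=O)(=O)c3c(C(C)C)cc(C(C)C)cc3C(C)C)[C@H](CCO[Si](C)(C)C(C)(C)C)[C@@]2(C)CCCC(C)(C)[C@H]12 | intermediate
7 | di-tert-butyl dicarbonate (Boc2O) | CC(C)(C)OC(=O)OC(=O)OC(C)(C)C | starting material
8 | 8-lithio-12-(TBSO)-13,14,15,16,17-pentanorlabd-7-ene (C8-vinyllithium) | C1C=C([Li])[C@H](CCO[Si](C)(C)C(C)(C)C)[C@@]2(C)CCCC(C)(C)[C@H]12 | intermediate
9 | tert-butyl 12-(TBSO)-13,14,15,16-tetranorlabd-7-en-17-oate | C1C=C(C(=O)OC(C)(C)C)[C@H](CCO[Si](C)(C)C(C)(C)C)[C@@]2(C)CCCC(C)(C)[C@H]12 | intermediate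
10 | 17-tert-butoxy-12,17-bis(TBSO)-13,14,15,16-tetranorlabda-6,8(17)-diene (silyl ketene acetal of 9; C8=C17 geometry undefined, mixture) | C1=CC(=C(OC(C)(C)C)O[Si](C)(C)C(C)(C)C)[C@H](CCO[Si](C)(C)C(C)(C)C)[C@@]2(C)CCCC(C)(C)[C@H]12 | intermediate
11 | (diacetoxyiodo)benzene, PhI(OAc)2 | CC(=O)OI(OC(C)=O)c1ccccc1 | starting material
12 | tiglic acid, (E)-2-methylbut-2-enoic acid | C/C=C(\C)C(=O)O | starting material
13 | [bis(tigloyloxy)iodo]benzene, PhI(O2C–C(CH3)=CHCH3)2, both acyl groups E | C/C=C(\C)C(=O)OI(OC(=O)/C(C)=C/C)c1ccccc1 | intermediate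
14 | tert-butyl 12-(TBSO)-6α-tigloyloxy-13,14,15,16-tetranorlabd-7-en-17-oate (6S) | C/C=C(\C)C(=O)O[C@H]1C=C(C(=O)OC(C)(C)C)[C@H](CCO[Si](C)(C)C(C)(C)C)[C@@]2(C)CCCC(C)(C)[C@H]12 | intermediate
15 | tert-butyl 12-hydroxy-6α-tigloyloxy-13,14,15,16-tetranorlabd-7-en-17-oate | C/C=C(\C)C(=O)O[C@H]1C=C(C(=O)OC(C)(C)C)[C@H](CCO)[C@@]2(C)CCCC(C)(C)[C@H]12 | intermediate
16 | tert-butyl 12-iodo-6α-tigloyloxy-13,14,15,16-tetranorlabd-7-en-17-oate | C/C=C(\C)C(=O)O[C@H]1C=C(C(=O)OC(C)(C)C)[C@H](CCI)[C@@]2(C)CCCC(C)(C)[C@H]12 | intermediate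
17 | 3-bromo-2(5H)-furanone | BrC1=CCOC1=O | starting material
18 | C12 alkylzinc iodide of 16 | C/C=C(\C)C(=O)O[C@H]1C=C(C(=O)OC(C)(C)C)[C@H](CC[Zn]I)[C@@]2(C)CCCC(C)(C)[C@H]12 | intermediate
19 | tert-butyl 6α-tigloyloxylabda-7,13-dien-16,15-olid-17-oate | C/C=C(\C)C(=O)O[C@H]1C=C(C(=O)OC(C)(C)C)[C@H](CCC2=CCOC2=O)[C@@]2(C)CCCC(C)(C)[C@H]12 | intermediate
20 | (5S,6S,9R,10R)-6α-tigloyloxylabda-7,13-dien-16,15-olid-17-oic acid (CNP0245290.2) | C/C=C(\C)C(=O)O[C@H]1C=C(C(=O)O)[C@H](CCC2=CCOC2=O)[C@@]2(C)CCCC(C)(C)[C@H]12 | target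

## Step count and risk

Total step count: 13 (12 on the main line plus the one-step preparation of reagent 13).
Longest linear sequence: 12 steps from (+)-sclareolide (steps 1–7 and 9–13).

The three steps most likely to fail:

**Step 9 (the proposed γ-acyloxylation).** The carboxylate could go to C8 instead (α-acyloxy β,γ-unsaturated ester), the enolonium could lose H5 to give the 5,7-dienoate, or the face selectivity could be poor. The fallback is known chemistry, sets out from 10 and comes back at 14. Kinetic protonation of 10 at C8 (AcOH, THF, −78 °C) gives the deconjugated ester tert-butyl 12-(TBSO)-13,14,15,16-tetranorlabd-6-en-17-oate F1 as a mixture of C8 epimers. mCPBA (NaHCO3, CH2Cl2, 0 °C) epoxidises its Δ6 alkene from the unshielded α-face to tert-butyl 6α,7α-epoxy-12-(TBSO)-13,14,15,16-tetranorlabdan-17-oate F2. DBU (CH2Cl2, rt) opens the epoxide by E1cB elimination to tert-butyl 6α-hydroxy-12-(TBSO)-13,14,15,16-tetranorlabd-7-en-17-oate F3, which erases C8 and fixes 6α-OH. Yamaguchi esterification of F3 with tiglic acid 12 (2,4,6-trichlorobenzoyl chloride, Et3N, DMAP, toluene) then gives 14.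

**Step 6 (Shapiro carboxylation).** Dianion formation on the hindered hydrazone may be incomplete, or the vinyllithium may be protonated before it meets Boc2O. The fallback sets out from 5 and comes back at 9. Kinetic enolisation at C7 and triflation (KN(SiMe3)2, PhNTf2, THF, −78 °C) give 12-(TBSO)-13,14,15,16,17-pentanorlabd-7-en-8-yl trifluoromethanesulfonate F4. Hydroxycarbonylation (Pd(OAc)2, dppf, CO 1 atm, KOAc, DMF, 60 °C, aqueous work-up; zerovalent palladium formed in situ) gives 12-(TBSO)-13,14,15,16-tetranorlabd-7-en-17-oic acid F5. Esterification with Boc2O, cat. DMAP and t-BuOH then gives 9.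

**Step 12 (Negishi coupling).** Zinc insertion may be sluggish, the alkylzinc may be protonated or undergo β-hydride elimination on palladium, or zerovalent palladium may ionise the allylic tiglate. The fallback sets out from 16 and comes back at 19, and builds the butenolide by metathesis instead of cross-coupling. Alkylation of the sodium salt of allyl diethylphosphonoacetate with 16 (NaH, DMF, 50 °C) gives tert-butyl 13-(allyloxycarbonyl)-13-(diethoxyphosphoryl)-6α-tigloyloxy-14,15,16-trinorlabd-7-en-17-oate F6 (C13 epimers). Horner–Wadsworth–Emmons methylenation ((CH2O)n, K2CO3, THF, 60 °C) gives the allyl 2-alkylacrylate, tert-butyl 13-(allyloxycarbonyl)-13-methylene-6α-tigloyloxy-14,15,16-trinorlabd-7-en-17-oate F7. Ring-closing metathesis with the second-generation Grubbs catalyst [RuCl2(H2IMes)(PCy3)(=CHPh)] (CH2Cl2, 40 °C) closes the butenolide and gives 19.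

## Further compounds

F1 | step 9 | tert-butyl 12-(TBSO)-13,14,15,16-tetranorlabd-6-en-17-oate (C8 epimers) | C1=CC(C(=O)OC(C)(C)C)[C@H](CCO[Si](C)(C)C(C)(C)C)[C@@]2(C)CCCC(C)(C)[C@H]12
F2 | step 9 | tert-butyl 6α,7α-epoxy-12-(TBSO)-13,14,15,16-tetranorlabdan-17-oate (C8 epimers) | [C@@H]12O[C@H]2C(C(=O)OC(C)(C)C)[C@H](CCO[Si](C)(C)C(C)(C)C)[C@@]3(C)CCCC(C)(C)[C@H]13
F3 | step 9 | tert-butyl 6α-hydroxy-12-(TBSO)-13,14,15,16-tetranorlabd-7-en-17-oate | O[C@H]1C=C(C(=O)OC(C)(C)C)[C@H](CCO[Si](C)(C)C(C)(C)C)[C@@]2(C)CCCC(C)(C)[C@H]12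
F4 | step 6 | 12-(TBSO)-13,14,15,16,17-pentanorlabd-7-en-8-yl trifluoromethanesulfonate | C1C=C(OS(=O)(=O)C(F)(F)F)[C@H](CCO[Si](C)(C)C(C)(C)C)[C@@]2(C)CCCC(C)(C)[C@H]12
F5 | step 6 | 12-(TBSO)-13,14,15,16-tetranorlabd-7-en-17-oic acid | C1C=C(C(=O)O)[C@H](CCO[Si](C)(C)C(C)(C)C)[C@@]2(C)CCCC(C)(C)[C@H]12
F6 | step 12 | tert-butyl 13-(allyloxycarbonyl)-13-(diethoxyphosphoryl)-6α-tigloyloxy-14,15,16-trinorlabd-7-en-17-oate (C13 epimers) | C/C=C(\C)C(=O)O[C@H]1C=C(C(=O)OC(C)(C)C)[C@H](CCC(C(=O)OCC=C)P(=O)(OCC)OCC)[C@@]2(C)CCCC(C)(C)[C@H]12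
F7 | step 12 | tert-butyl 13-(allyloxycarbonyl)-13-methylene-6α-tigloyloxy-14,15,16-trinorlabd-7-en-17-oate | C/C=C(\C)C(=O)O[C@H]1C=C(C(=O)OC(C)(C)C)[C@H](CCC(=C)C(=O)OCC=C)[C@@]2(C)CCCC(C)(C)[C@H]12
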